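Locants: ring C1 is the C–OH carbon flanked by C2 (CH3) and C6 (chain), C4 is the second C–O carbon; the chain runs from C1' (benzylic CH2) to C15' (tertiary carbinol).
Ring cut at C4–C5, C6–C1 and C1–C2: the ring carries OH on C1, CH3 on C2, O on C4, the chain on C6 and only H on C3 and C5, so it divides into a methoxy(propenyl)carbene ligand on chromium (C4, C3, C2), one carbonyl ligand (C1) and a terminal alkyne (C5, C6); the oxidation-sensitive ring is therefore built last.
Chain cuts: C1'–C≡ (allylic bromide + ethynyl), C1'–C2' with C3'–CH3 and C5'–C6' with C7'–CH3 (alkyne methylalumination/formaldehyde, twice), C4'–C5' (allenylboration), C9'–C10' (alkyl–alkyl coupling), C12'–C13' (aldehyde + alkenyl iodide).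
Forward order: C10'–C12' bromide + C6'–C9' Grignard reagent, first carboalumination (C5'), oxidation, allenylboration (C2'–C4'), second carboalumination (C1'), ethynylation, acetate, enone at C12'–C15', benzannulation, oxidative demethylation, reduction.
Stereochemistry: C11' (S) is bought with (R)-3-bromo-2-methylpropan-1-ol; C5' (S) comes from catalyst-controlled Si-face allenylboration; 2'E and 6'E from syn-carboalumination; 13'E from syn-hydrostannylation.

Key step: step 18

Remark: compound 26 is carried as both C12' epimers, which converge in step 16, and the η6-bound Cr(CO)3 unit of 33 is written as a separate fragment in its SMILES.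

Step 1
Reactants: 1 (R)-3-bromo-2-methylpropan-1-ol
Product: 2 (R)-(3-bromo-2-methylpropoxy)(tert-butyl)dimethylsilane
Conditions: TBSCl, imidazole, CH2Cl2, 0 °C to rt
Reagents that add atoms: tert-butyldimethylsilyl chloride (TBSCl), CC(C)(C)[Si](C)(C)Cl
Why: Standard silylation of a primary alcohol masks the future C12' oxygen for the organometallic steps ahead and does not touch the stereocentre that becomes C11'.

Step 2
Reactants: 2 (R)-(3-bromo-2-methylpropoxy)(tert-butyl)dimethylsilane; 3 (4-bromobut-1-yn-1-yl)trimethylsilane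
Product: 5 (S)-tert-butyldimethyl{[2-methyl-7-(trimethylsilyl)hept-6-yn-1-yl]oxy}silane, via Grignard reagent 4 (not isolated)
Conditions: 3, Mg, THF, rt to 40 °C; then 2, Li2CuCl4 (5 mol%), THF/NMP, −10 °C to rt
Reagents that add atoms: none
Why: Copper-catalysed coupling of an alkyl Grignard reagent with a primary alkyl bromide (Kochi coupling) forms C9'–C10' by substitution next to, not at, the stereocentre, and the C-silyl group keeps the alkyne from quenching the Grignard reagent.

Step 3
Reactants: 5 (S)-tert-butyldimethyl{[2-methyl-7-(trimethylsilyl)hept-6-yn-1-yl]oxy}silane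
Product: 6 (S)-tert-butyldimethyl[(2-methylhept-6-yn-1-yl)oxy]silane
Conditions: K2CO3 (cat.), MeOH, rt
Reagents that add atoms: none
Why: Base-catalysed methanolysis cleaves the alkynyl C–Si bond selectively, since the primary TBS ether is stable to K2CO3 in methanol.

Step 4
Reactants: 6 (S)-tert-butyldimethyl[(2-methylhept-6-yn-1-yl)oxy]silane
Product: 9 (2E,7S)-8-[(tert-butyldimethylsilyl)oxy]-3,7-dimethyloct-2-en-1-ol, via alkenylalane 7 (not isolated), via lithium alanate 8 (not isolated)
Conditions: AlMe3, Cp2ZrCl2 (25 mol%), CH2Cl2, 0 °C to rt; evaporation; n-BuLi, THF/hexane, −78 to 0 °C; (CH2O)n, rt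
Reagents that add atoms: trimethylaluminium, C[Al](C)C; formaldehyde (as paraformaldehyde), C=O
Why: Negishi carboalumination adds CH3 and Al syn across the terminal alkyne with Al on the terminal carbon, which fixes the 6'E geometry, and the derived alanate is hydroxymethylated by formaldehyde with retention at the alkenyl carbon.

Step 5
Reactants: 9 (2E,7S)-8-[(tert-butyldimethylsilyl)oxy]-3,7-dimethyloct-2-en-1-ol
Product: 10 (2E,7S)-8-[(tert-butyldimethylsilyl)oxy]-3,7-dimethyloct-2-enal
Conditions: MnO2, CH2Cl2, rt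
Reagents that add atoms: none
Why: MnO2 oxidises the allylic alcohol to the enal chemoselectively and is not expected to affect the alkene geometry or the silyl ether.

Step 6
Reactants: 10 (2E,7S)-8-[(tert-butyldimethylsilyl)oxy]-3,7-dimethyloct-2-enal; 11 4,4,5,5-tetramethyl-2-(propa-1,2-dien-1-yl)-1,3,2-dioxaborolane (allenylboronic acid pinacol ester)
Product: 12 (4S,5E,10S)-11-[(tert-butyldimethylsilyl)oxy]-6,10-dimethylundec-5-en-1-yn-4-ol
Conditions: (S)-3,3'-bis(2,4,6-triisopropylphenyl)-1,1'-binaphthyl-2,2'-diyl hydrogen phosphate (10 mol%), 4 Å molecular sieves, toluene, 0 °C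
Reagents that add atoms: none
Why: Chiral phosphoric acid-catalysed allenylboration runs through a closed six-membered SE2' transition state in which the acid binds a boronate oxygen and the formyl hydrogen, and the (S)-catalyst is expected, by the model established for the related allylboration, to expose the Si face of the enal and so set C5' as S.

Step 7
Reactants: 12 (4S,5E,10S)-11-[(tert-butyldimethylsilyl)oxy]-6,10-dimethylundec-5-en-1-yn-4-ol
Product: 15 (2E,5S,6E,11S)-12-[(tert-butyldimethylsilyl)oxy]-3,7,11-trimethyldodeca-2,6-diene-1,5-diol, via alkenylalane alkoxide 13 (not isolated), via lithium alanate 14 (not isolated)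
Conditions: AlMe3 (4 equiv), Cp2ZrCl2 (50 mol%), CH2Cl2, 0 °C to rt; evaporation; n-BuLi, THF/hexane, −78 to 0 °C; (CH2O)n, rt
Reagents that add atoms: trimethylaluminium, C[Al](C)C; formaldehyde (as paraformaldehyde), C=O
Why: A second Negishi carboalumination, with the homopropargylic hydroxyl carried as its aluminium alkoxide, sets the 2'E trisubstituted alkene by syn addition, and formaldehyde trapping of the alanate installs C1' as a primary allylic alcohol.

Step 8
Reactants: 15 (2E,5S,6E,11S)-12-[(tert-butyldimethylsilyl)oxy]-3,7,11-trimethyldodeca-2,6-diene-1,5-diol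
Product: 16 (2E,5S,6E,11S)-1-bromo-12-[(tert-butyldimethylsilyl)oxy]-3,7,11-trimethyldodeca-2,6-dien-5-ol
Conditions: CBr4 (1.1 equiv), PPh3 (1.1 equiv), CH2Cl2, −40 to −20 °C
Reagents that add atoms: carbon tetrabromide, BrC(Br)(Br)Br
Why: Appel bromination with about one equivalent of reagent at low temperature should select the unhindered primary allylic hydroxyl over the secondary one, and the E geometry of C2'=C3' keeps the C5' hydroxyl from closing onto C1'.

Step 9
Reactants: 16 (2E,5S,6E,11S)-1-bromo-12-[(tert-butyldimethylsilyl)oxy]-3,7,11-trimethyldodeca-2,6-dien-5-ol; 17 ethynylmagnesium bromide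
Product: 18 (4E,7S,8E,13S)-14-[(tert-butyldimethylsilyl)oxy]-5,9,13-trimethyltetradeca-4,8-dien-1-yn-7-ol
Conditions: 17 (4 equiv), CuBr·SMe2 (15 mol%), THF, −20 °C to rt
Reagents that add atoms: none
Why: Copper-catalysed coupling of an alkynyl Grignard reagent with a primary allylic bromide is expected to occur at the α-carbon with retention of the alkene geometry, giving the skipped enyne, while the excess reagent merely deprotonates the free hydroxyl.

Step 10
Reactants: 18 (4E,7S,8E,13S)-14-[(tert-butyldimethylsilyl)oxy]-5,9,13-trimethyltetradeca-4,8-dien-1-yn-7-ol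
Product: 19 (4E,7S,8E,13S)-14-[(tert-butyldimethylsilyl)oxy]-5,9,13-trimethyltetradeca-4,8-dien-1-yn-7-yl acetate
Conditions: Ac2O, pyridine, 4-(dimethylamino)pyridine (5 mol%), CH2Cl2, 0 °C to rt
Reagents that add atoms: acetic anhydride, CC(=O)OC(C)=O
Why: Nucleophile-catalysed acylation esterifies the secondary allylic alcohol with retention at C5' and uses no base strong enough to isomerise the skipped enyne.

Step 11
Reactants: 19 (4E,7S,8E,13S)-14-[(tert-butyldimethylsilyl)oxy]-5,9,13-trimethyltetradeca-4,8-dien-1-yn-7-yl acetate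
Product: 20 (4E,7S,8E,13S)-14-hydroxy-5,9,13-trimethyltetradeca-4,8-dien-1-yn-7-yl acetate
Conditions: HF·pyridine, pyridine, THF, 0 °C to rt
Reagents that add atoms: none
Why: Pyridine-buffered HF·pyridine cleaves the primary silyl ether by fluoride attack at silicon, conditions under which the allylic acetate and the terminal alkyne are stable.

Step 12
Reactants: 20 (4E,7S,8E,13S)-14-hydroxy-5,9,13-trimethyltetradeca-4,8-dien-1-yn-7-yl acetate
Product: 21 (4E,7S,8E,13S)-5,9,13-trimethyl-14-oxotetradeca-4,8-dien-1-yn-7-yl acetate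
Conditions: Dess–Martin periodinane, pyridine, CH2Cl2, 0 °C to rt
Reagents that add atoms: none
Why: Dess–Martin oxidation under pyridine buffer stops at the aldehyde and is mild enough to keep the α-stereocentre C11' from epimerising, the aldehyde being used directly.

Step 13
Reactants: 22 2-methylbut-3-yn-2-ol
Product: 23 (E)-2-methyl-4-(tributylstannyl)but-3-en-2-ol
Conditions: Bu3SnH, PdCl2(PPh3)2 (2 mol%), THF, 0 °C to rt
Reagents that add atoms: tributyltin hydride, CCCC[SnH](CCCC)CCCC
Why: Palladium-catalysed hydrostannylation adds H and Sn syn across the alkyne, and with a tertiary propargylic alcohol the tin should go to the terminal carbon, giving the E-alkenylstannane.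

Step 14
Reactants: 23 (E)-2-methyl-4-(tributylstannyl)but-3-en-2-ol
Product: 24 (E)-4-iodo-2-methylbut-3-en-2-ol
Conditions: I2, CH2Cl2, 0 °C
Reagents that add atoms: iodine, II
Why: Iododestannylation replaces tin by iodine with retention of the E geometry.

Step 15
Reactants: 21 (4E,7S,8E,13S)-5,9,13-trimethyl-14-oxotetradeca-4,8-dien-1-yn-7-yl acetate; 24 (E)-4-iodo-2-methylbut-3-en-2-ol
Product: 26 (4E,7S,8E,13S,15E)-14,17-dihydroxy-5,9,13,17-tetramethyloctadeca-4,8,15-trien-1-yn-7-yl acetate as both C14 epimers, via alkenylchromium reagent 25 (not isolated)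
Conditions: 24 (2 equiv), CrCl2 (6 equiv), NiCl2 (2 mol%), DMSO, rt
Reagents that add atoms: none
Why: In the Nozaki–Hiyama–Kishi reaction the alkenyl iodide is activated by the nickel co-catalyst and passed to chromium, and the weakly basic alkenylchromium reagent adds only to the aldehyde, tolerating the acetate, the free hydroxyl and the terminal alkyne and leaving C11' intact; the new carbinol centre is uncontrolled and is erased in step 16.

Step 16
Reactants: 26 (4E,7S,8E,13S,15E)-14,17-dihydroxy-5,9,13,17-tetramethyloctadeca-4,8,15-trien-1-yn-7-yl acetate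
Product: 27 (4E,7S,8E,13S,15E)-17-hydroxy-5,9,13,17-tetramethyl-14-oxooctadeca-4,8,15-trien-1-yn-7-yl acetate
Conditions: Dess–Martin periodinane, pyridine, CH2Cl2, 0 °C
Reagents that add atoms: none
Why: Dess–Martin oxidation converts both epimers of the secondary allylic alcohol into the same E-enone, while the tertiary alcohol cannot be oxidised.

Step 17
Reactants: 28 (E)-1-bromoprop-1-ene; 29 hexacarbonylchromium Cr(CO)6
Product: 32 pentacarbonyl[(E)-1-methoxybut-2-en-1-ylidene]chromium, via propenyllithium 30 (not isolated), via lithium acylchromate 31 (not isolated)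
Conditions: t-BuLi (2 equiv), Et2O, −78 °C; Cr(CO)6, Et2O, 0 °C to rt; Me3OBF4, CH2Cl2, 0 °C
Reagents that add atoms: trimethyloxonium tetrafluoroborate, C[O+](C)C.F[B-](F)(F)F
Why: Fischer carbene synthesis: bromine–lithium exchange with retention of the E geometry, addition of the alkenyllithium to a carbonyl ligand of Cr(CO)6 and O-methylation of the acylchromate with Meerwein's salt.

Step 18
Reactants: 27 (4E,7S,8E,13S,15E)-17-hydroxy-5,9,13,17-tetramethyl-14-oxooctadeca-4,8,15-trien-1-yn-7-yl acetate; 32 pentacarbonyl[(E)-1-methoxybut-2-en-1-ylidene]chromium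
Product: 34 (2E,5S,6E,11S,13E)-15-hydroxy-1-(2-hydroxy-5-methoxy-3-methylphenyl)-3,7,11,15-tetramethyl-12-oxohexadeca-2,6,13-trien-5-yl acetate, via tricarbonylchromium complex 33 (not isolated)
Conditions: 32 (1.5 equiv), degassed THF, 50 °C; then air, Et2O, rt
Reagents that add atoms: none
Why: Heating dissociates one carbonyl ligand from 32, the alkyne of 27 takes the free site and couples through its unsubstituted end with the carbene carbon (C4–C5), and the resulting vinylcarbene, whose carbene carbon is now C6, migrates onto a CO ligand (C6–C1) to give a chromium-bound dienylketene. The six-membered ring then closes by 6π-electrocyclisation of this dienylketene (C1–C2), and the cyclohexadienone formed moves its C2 hydrogen to oxygen to give the phenol, first as Cr(CO)3 complex 33, from which air releases 34. The closest known reaction is the Dötz benzannulation of alkenyl(alkoxy)carbene complexes of zerovalent chromium with terminal alkynes, applied here to a more functionalised alkyne. No stereocentre is created, and C5' and C11' are spectators under the neutral conditions. The step needs regioselectivity, which the size difference between H and CH2R on the alkyne should secure by placing the larger group next to the CO-derived C1, and chemoselectivity, which rests on the terminal alkyne being the best π-ligand present (the alkenes are trisubstituted or electron-poor) and on the single CH2 between the alkyne and C2'=C3', which rules out intramolecular cyclopropanation by the vinylcarbene.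

Step 19
Reactants: 34 (2E,5S,6E,11S,13E)-15-hydroxy-1-(2-hydroxy-5-methoxy-3-methylphenyl)-3,7,11,15-tetramethyl-12-oxohexadeca-2,6,13-trien-5-yl acetate
Product: 35 (2E,5S,6E,11S,13E)-15-hydroxy-3,7,11,15-tetramethyl-1-(5-methyl-3,6-dioxocyclohexa-1,4-dien-1-yl)-12-oxohexadeca-2,6,13-trien-5-yl acetate
Conditions: (NH4)2Ce(NO3)6 (2.5 equiv), MeCN/H2O, 0 °C
Reagents that add atoms: water, O
Why: Oxidative demethylation of a p-methoxyphenol by (NH4)2Ce(NO3)6 (two one-electron oxidations, attack of water at C4, loss of methanol) should give the p-quinone much faster than the isolated alkenes or the enone can react.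

Step 20
Reactants: 35 (2E,5S,6E,11S,13E)-15-hydroxy-3,7,11,15-tetramethyl-1-(5-methyl-3,6-dioxocyclohexa-1,4-dien-1-yl)-12-oxohexadeca-2,6,13-trien-5-yl acetate
Product: 36 (2E,5S,6E,11S,13E)-1-(2,5-dihydroxy-3-methylphenyl)-15-hydroxy-3,7,11,15-tetramethyl-12-oxohexadeca-2,6,13-trien-5-yl acetate
Conditions: Na2S2O4, EtOAc/H2O, rt, under argon
Reagents that add atoms: none
Why: Dithionite reduction of the quinone in a two-phase system gives the hydroquinone under near-neutral conditions that leave the enone, the acetate and both stereocentres untouched.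

Compound list
1 | (R)-3-bromo-2-methylpropan-1-ol | BrC[C@H](C)CO | starting material
2 | (R)-(3-bromo-2-methylpropoxy)(tert-butyl)dimethylsilane | BrC[C@H](C)CO[Si](C)(C)C(C)(C)C | intermediate
3 | (4-bromobut-1-yn-1-yl)trimethylsilane | C[Si](C)(C)C#CCCBr | starting material
4 | [4-(trimethylsilyl)but-3-yn-1-yl]magnesium bromide | C[Si](C)(C)C#CCC[Mg]Br | intermediate
5 | (S)-tert-butyldimethyl{[2-methyl-7-(trimethylsilyl)hept-6-yn-1-yl]oxy}silane | C[Si](C)(C)C#CCCC[C@H](C)CO[Si](C)(C)C(C)(C)C | intermediate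
6 | (S)-tert-butyldimethyl[(2-methylhept-6-yn-1-yl)oxy]silane | C#CCCC[C@H](C)CO[Si](C)(C)C(C)(C)C | intermediate
7 | {(1E,6S)-7-[(tert-butyldimethylsilyl)oxy]-2,6-dimethylhept-1-en-1-yl}dimethylalane | C[Al](C)/C=C(\C)CCC[C@H](C)CO[Si](C)(C)C(C)(C)C | intermediate
8 | lithium butyl{(1E,6S)-7-[(tert-butyldimethylsilyl)oxy]-2,6-dimethylhept-1-en-1-yl}dimethylaluminate | [Li+].CCCC[Al-](C)(C)/C=C(\C)CCC[C@H](C)CO[Si](C)(C)C(C)(C)C | intermediate
9 | (2E,7S)-8-[(tert-butyldimethylsilyl)oxy]-3,7-dimethyloct-2-en-1-ol | OC/C=C(\C)CCC[C@H](C)CO[Si](C)(C)C(C)(C)C | intermediate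
10 | (2E,7S)-8-[(tert-butyldimethylsilyl)oxy]-3,7-dimethyloct-2-enal | O=C/C=C(\C)CCC[C@H](C)CO[Si](C)(C)C(C)(C)C | intermediate
11 | 4,4,5,5-tetramethyl-2-(propa-1,2-dien-1-yl)-1,3,2-dioxaborolane | C=C=CB1OC(C)(C)C(C)(C)O1 | starting material
12 | (4S,5E,10S)-11-[(tert-butyldimethylsilyl)oxy]-6,10-dimethylundec-5-en-1-yn-4-ol | C#CC[C@H](O)/C=C(\C)CCC[C@H](C)CO[Si](C)(C)C(C)(C)C | intermediate
13 | [(1E,4S,5E,10S)-11-[(tert-butyldimethylsilyl)oxy]-4-[(dimethylalumanyl)oxy]-2,6,10-trimethylundeca-1,5-dien-1-yl]dimethylalane | C[Al](C)/C=C(\C)C[C@H](O[Al](C)C)/C=C(\C)CCC[C@H](C)CO[Si](C)(C)C(C)(C)C | intermediate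
14 | lithium butyl[(1E,4S,5E,10S)-11-[(tert-butyldimethylsilyl)oxy]-4-[(dimethylalumanyl)oxy]-2,6,10-trimethylundeca-1,5-dien-1-yl]dimethylaluminate | [Li+].CCCC[Al-](C)(C)/C=C(\C)C[C@H](O[Al](C)C)/C=C(\C)CCC[C@H](C)CO[Si](C)(C)C(C)(C)C | intermediate
15 | (2E,5S,6E,11S)-12-[(tert-butyldimethylsilyl)oxy]-3,7,11-trimethyldodeca-2,6-diene-1,5-diol | OC/C=C(\C)C[C@H](O)/C=C(\C)CCC[C@H](C)CO[Si](C)(C)C(C)(C)C | intermediate
16 | (2E,5S,6E,11S)-1-bromo-12-[(tert-butyldimethylsilyl)oxy]-3,7,11-trimethyldodeca-2,6-dien-5-ol | BrC/C=C(\C)C[C@H](O)/C=C(\C)CCC[C@H](C)CO[Si](C)(C)C(C)(C)C | intermediate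
17 | ethynylmagnesium bromide | C#C[Mg]Br | starting material
18 | (4E,7S,8E,13S)-14-[(tert-butyldimethylsilyl)oxy]-5,9,13-trimethyltetradeca-4,8-dien-1-yn-7-ol | C#CC/C=C(\C)C[C@H](O)/C=C(\C)CCC[C@H](C)CO[Si](C)(C)C(C)(C)C | intermediate
19 | (4E,7S,8E,13S)-14-[(tert-butyldimethylsilyl)oxy]-5,9,13-trimethyltetradeca-4,8-dien-1-yn-7-yl acetate | CC(=O)O[C@H](/C=C(\C)CCC[C@H](C)CO[Si](C)(C)C(C)(C)C)C/C(C)=C/CC#C | intermediate
20 | (4E,7S,8E,13S)-14-hydroxy-5,9,13-trimethyltetradeca-4,8-dien-1-yn-7-yl acetate | CC(=O)O[C@H](/C=C(\C)CCC[C@H](C)CO)C/C(C)=C/CC#C | intermediate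
21 | (4E,7S,8E,13S)-5,9,13-trimethyl-14-oxotetradeca-4,8-dien-1-yn-7-yl acetate | CC(=O)O[C@H](/C=C(\C)CCC[C@H](C)C=O)C/C(C)=C/CC#C | intermediate
22 | 2-methylbut-3-yn-2-ol | CC(C)(O)C#C | starting material
23 | (E)-2-methyl-4-(tributylstannyl)but-3-en-2-ol | CCCC[Sn](CCCC)(CCCC)/C=C/C(C)(C)O | intermediate
24 | (E)-4-iodo-2-methylbut-3-en-2-ol | CC(C)(O)/C=C/I | intermediate
25 | dichloro[(E)-3-hydroxy-3-methylbut-1-en-1-yl]chromium | CC(C)(O)/C=C/[Cr](Cl)Cl | intermediate
26 | (4E,7S,8E,13S,15E)-14,17-dihydroxy-5,9,13,17-tetramethyloctadeca-4,8,15-trien-1-yn-7-yl acetate (both C14 epimers) | CC(=O)O[C@H](/C=C(\C)CCC[C@H](C)C(O)/C=C/C(C)(C)O)C/C(C)=C/CC#C | intermediate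
27 | (4E,7S,8E,13S,15E)-17-hydroxy-5,9,13,17-tetramethyl-14-oxooctadeca-4,8,15-trien-1-yn-7-yl acetate | CC(=O)O[C@H](/C=C(\C)CCC[C@H](C)C(=O)/C=C/C(C)(C)O)C/C(C)=C/CC#C | intermediate
28 | (E)-1-bromoprop-1-ene | C/C=C/Br | starting material
29 | hexacarbonylchromium Cr(CO)6 | O=C=[Cr](=C=O)(=C=O)(=C=O)(=C=O)=C=O | starting material
30 | (E)-prop-1-en-1-yllithium | [Li]/C=C/C | intermediate
31 | lithium pentacarbonyl[(E)-1-oxidobut-2-en-1-ylidene]chromate | [Li+].[O-]C(/C=C/C)=[Cr](=C=O)(=C=O)(=C=O)(=C=O)=C=O | intermediate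
32 | pentacarbonyl[(E)-1-methoxybut-2-en-1-ylidene]chromium | COC(/C=C/C)=[Cr](=C=O)(=C=O)(=C=O)(=C=O)=C=O | intermediate
33 | tricarbonylchromium η6-arene complex of 34 | CC(=O)O[C@H](/C=C(\C)CCC[C@H](C)C(=O)/C=C/C(C)(C)O)C/C(C)=C/Cc1cc(OC)cc(C)c1O.[Cr](=C=O)(=C=O)=C=O | intermediate
34 | (2E,5S,6E,11S,13E)-15-hydroxy-1-(2-hydroxy-5-methoxy-3-methylphenyl)-3,7,11,15-tetramethyl-12-oxohexadeca-2,6,13-trien-5-yl acetate | CC(=O)O[C@H](/C=C(\C)CCC[C@H](C)C(=O)/C=C/C(C)(C)O)C/C(C)=C/Cc1cc(OC)cc(C)c1O | intermediate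
35 | (2E,5S,6E,11S,13E)-15-hydroxy-3,7,11,15-tetramethyl-1-(5-methyl-3,6-dioxocyclohexa-1,4-dien-1-yl)-12-oxohexadeca-2,6,13-trien-5-yl acetate | CC(=O)O[C@H](/C=C(\C)CCC[C@H](C)C(=O)/C=C/C(C)(C)O)C/C(C)=C/CC1=CC(=O)C=C(C)C1=O | intermediate
36 | (2E,5S,6E,11S,13E)-1-(2,5-dihydroxy-3-methylphenyl)-15-hydroxy-3,7,11,15-tetramethyl-12-oxohexadeca-2,6,13-trien-5-yl acetate | CC(=O)O[C@H](/C=C(\C)CCC[C@H](C)C(=O)/C=C/C(C)(C)O)C/C(C)=C/Cc1cc(O)cc(C)c1O | target

Total step count: 20. Longest linear sequence: 17 steps (steps 1–12, 15, 16, 18, 19, 20, from compound 1); steps 13–14 and step 17 are side branches.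

Steps most likely to fail

Step 18. The carbene complex may be consumed at the electron-poor C13'=C14' bond of the enone (cyclopropanation, displacement of the alkyne at the metal), or low-valent chromium residues may reduce the enone, so that alkyne insertion no longer dominates. The fallback moves the benzannulation one oxidation level back and keeps the same ring construction. It sets out from allylic alcohol 26, which reacts with 32 under the conditions of step 18 (THF, 50 °C, then air) to give, through tricarbonylchromium complex F1, the C12'-hydroxy methoxyphenol F2. Oxidation with (NH4)2Ce(NO3)6 in MeCN/H2O at 0 °C then gives the C12'-hydroxy quinone F3, and Dess–Martin periodinane oxidises its secondary allylic alcohol to the enone. This is quinone 35, where the route is rejoined before the final reduction.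

Step 8. Activation may not stay at C1': the secondary allylic C5' hydroxyl can be brominated or can ionise (allylic transposition, elimination to a triene), a weakness already latent when its aluminium alkoxide meets AlMe3 in step 7. The fallback protects this hydroxyl before the chain is extended. It sets out from 12, which Et3SiCl and imidazole convert into triethylsilyl ether F4. Carboalumination (AlMe3, Cp2ZrCl2), through alkenylalane F5 and lithium alanate F6, followed by formaldehyde gives allylic alcohol F7; CBr4/PPh3 gives allylic bromide F8; ethynylmagnesium bromide 17 with CuBr·SMe2 gives silyl-protected enyne F9. Pyridinium p-toluenesulfonate in MeOH at 0 °C then removes the secondary triethylsilyl ether but not the primary TBS ether, and the route is rejoined at 18.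

Step 6. Facial discrimination in the allenylboration of a β,β-disubstituted enal may be poor, which would give C5' epimers that cannot be separated because the second stereocentre is remote. The fallback corrects the carbinol by oxidation and reagent-controlled reduction. It sets out from 12 of insufficient purity, which Dess–Martin periodinane (pyridine, CH2Cl2, 0 °C) oxidises to ynone F10, kept free of base to avoid alkyne-to-allene isomerisation. Corey–Bakshi–Shibata reduction with catecholborane and (R)-1-methyl-3,3-diphenyltetrahydro-1H,3H-pyrrolo[1,2-c][1,3,2]oxazaborole at −78 °C, in which the alkenyl group acts as the large substituent, should deliver the (4S)-alcohol, and the route is rejoined at 12.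

Further compounds
F1 | step 18 | tricarbonylchromium η6-arene complex of F2 | CC(=O)O[C@H](/C=C(\C)CCC[C@H](C)C(O)/C=C/C(C)(C)O)C/C(C)=C/Cc1cc(OC)cc(C)c1O.[Cr](=C=O)(=C=O)=C=O
F2 | step 18 | (2E,5S,6E,11S,13E)-12,15-dihydroxy-1-(2-hydroxy-5-methoxy-3-methylphenyl)-3,7,11,15-tetramethylhexadeca-2,6,13-trien-5-yl acetate (both C12 epimers) | CC(=O)O[C@H](/C=C(\C)CCC[C@H](C)C(O)/C=C/C(C)(C)O)C/C(C)=C/Cc1cc(OC)cc(C)c1O
F3 | step 18 | (2E,5S,6E,11S,13E)-12,15-dihydroxy-3,7,11,15-tetramethyl-1-(5-methyl-3,6-dioxocyclohexa-1,4-dien-1-yl)hexadeca-2,6,13-trien-5-yl acetate (both C12 epimers) | CC(=O)O[C@H](/C=C(\C)CCC[C@H](C)C(O)/C=C/C(C)(C)O)C/C(C)=C/CC1=CC(=O)C=C(C)C1=O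
F4 | step 8 | (4S,5E,10S)-11-[(tert-butyldimethylsilyl)oxy]-6,10-dimethyl-4-[(triethylsilyl)oxy]undec-5-en-1-yne | C#CC[C@H](O[Si](CC)(CC)CC)/C=C(\C)CCC[C@H](C)CO[Si](C)(C)C(C)(C)C
F5 | step 8 | [(1E,4S,5E,10S)-11-[(tert-butyldimethylsilyl)oxy]-2,6,10-trimethyl-4-[(triethylsilyl)oxy]undeca-1,5-dien-1-yl]dimethylalane | C[Al](C)/C=C(\C)C[C@H](O[Si](CC)(CC)CC)/C=C(\C)CCC[C@H](C)CO[Si](C)(C)C(C)(C)C
F6 | step 8 | lithium butyl[(1E,4S,5E,10S)-11-[(tert-butyldimethylsilyl)oxy]-2,6,10-trimethyl-4-[(triethylsilyl)oxy]undeca-1,5-dien-1-yl]dimethylaluminate | [Li+].CCCC[Al-](C)(C)/C=C(\C)C[C@H](O[Si](CC)(CC)CC)/C=C(\C)CCC[C@H](C)CO[Si](C)(C)C(C)(C)C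
F7 | step 8 | (2E,5S,6E,11S)-12-[(tert-butyldimethylsilyl)oxy]-3,7,11-trimethyl-5-[(triethylsilyl)oxy]dodeca-2,6-dien-1-ol | OC/C=C(\C)C[C@H](O[Si](CC)(CC)CC)/C=C(\C)CCC[C@H](C)CO[Si](C)(C)C(C)(C)C
F8 | step 8 | (2E,5S,6E,11S)-1-bromo-12-[(tert-butyldimethylsilyl)oxy]-3,7,11-trimethyl-5-[(triethylsilyl)oxy]dodeca-2,6-diene | BrC/C=C(\C)C[C@H](O[Si](CC)(CC)CC)/C=C(\C)CCC[C@H](C)CO[Si](C)(C)C(C)(C)C
F9 | step 8 | (4E,7S,8E,13S)-14-[(tert-butyldimethylsilyl)oxy]-5,9,13-trimethyl-7-[(triethylsilyl)oxy]tetradeca-4,8-dien-1-yne | C#CC/C=C(\C)C[C@H](O[Si](CC)(CC)CC)/C=C(\C)CCC[C@H](C)CO[Si](C)(C)C(C)(C)C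
F10 | step 6 | (5E,10S)-11-[(tert-butyldimethylsilyl)oxy]-6,10-dimethylundec-5-en-1-yn-4-one | C#CCC(=O)/C=C(\C)CCC[C@H](C)CO[Si](C)(C)C(C)(C)C
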